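**Assumption:** the target has no stereocentre or other stereogenic element (it is achiral), so "single enantiomer" is taken to mean the constitution given and no stereocontrol is needed.

## Retrosynthetic overview

1. The usual disconnection (acylating 3-(4-hydroxyphenyl)propan-1-ol with docosanoic acid or its chloride) is not used.
2. Target 6 is cut at the aryl C(sp2)–C(sp3) bond: a Ni-catalysed reductive cross-electrophile coupling of unprotected 4-bromophenol 5 with 3-bromopropyl docosanoate 4, the ester carried through intact.
3. Compound 4 is cut at the alkyl C–O bond: SN2 of docosanoate on excess 1,3-dibromopropane 2, so no alcohol is acylated anywhere.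
4. No ring is formed (the benzene ring is bought in 5), there are no protecting groups and no stereocentres.

## Route

**Step 1**
Reactants: 1 docosanoic acid (behenic acid, 1.0 equiv); 2 1,3-dibromopropane (5 equiv)
Product: 4 3-bromopropyl docosanoate, via potassium docosanoate 3 (not isolated)
Conditions: K2CO3 (1.1 equiv), DMF, 70 °C, 6 h; excess 2 distilled off under vacuum; recrystallised from acetone at 0 °C
Reagents that add atoms: none
Why: Carboxylate O-alkylation (SN2) of the potassium soap formed in the flask on a primary bromide; the five-fold excess of dibromide suppresses the second displacement that would give the 1,3-diester.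

**Step 2**
Reactants: 4 3-bromopropyl docosanoate (1.1 equiv); 5 4-bromophenol (1.0 equiv)
Product: 6 3-(4-hydroxyphenyl)propyl docosanoate (target)
Conditions: NiI2·xH2O (7 mol%), 1,10-phenanthroline (7 mol%), NaI (25 mol%), pyridine (10 mol%), Zn dust (2 equiv), DMPU, 80 °C, 16 h; 1 M HCl work-up
Reagents that add atoms: none
Why: Nickel-catalysed reductive cross-electrophile coupling (Weix-type): (phen)Ni(0) inserts selectively into the aryl C–Br bond, the primary alkyl bromide enters as an alkyl radical captured at arylnickel(II), and reductive elimination forms the C(sp2)–C(sp3) bond; no basic organometallic reagent is preformed, so the ester survives, and unprotected bromophenols are known to couple under these conditions.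

## Compound list

1 | docosanoic acid (behenic acid) | CCCCCCCCCCCCCCCCCCCCCC(=O)O | starting material
2 | 1,3-dibromopropane | BrCCCBr | starting material
3 | potassium docosanoate | CCCCCCCCCCCCCCCCCCCCCC(=O)[O-].[K+] | intermediate
4 | 3-bromopropyl docosanoate | CCCCCCCCCCCCCCCCCCCCCC(=O)OCCCBr | intermediate
5 | 4-bromophenol | Oc1ccc(Br)cc1 | starting material
6 | 3-(4-hydroxyphenyl)propyl docosanoate (achiral) | CCCCCCCCCCCCCCCCCCCCCC(=O)OCCCc1ccc(O)cc1 | target

## Step count, sequence and risks

Total step count: 2. Longest linear sequence: 2 (1 → 4 → 6).

The route has only two steps, so both are ranked, the more fragile first; there is no third step to rank.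

**Most likely to fail: step 2.** The acidic phenol O–H can divert aryl- or alkylnickel intermediates to hydrodehalogenation (phenol, propyl docosanoate). The electron-rich aryl bromide adds slowly, which favours alkyl dimer and β-hydride elimination to the allyl ester. The waxy C22 ester may also dissolve poorly in DMPU. The fallback replaces the electrophile–electrophile coupling by a B-alkyl Suzuki–Miyaura coupling. It sets out from 1: alkylation of 1 with allyl bromide (K2CO3, DMF, 50 °C) gives allyl docosanoate F1. Anti-Markovnikov hydroboration with 9-BBN-H (THF, 0 °C to rt; esters are not reduced) gives 3-(9-borabicyclo[3.3.1]nonan-9-yl)propyl docosanoate F2, which is used as its THF solution without isolation. Coupling of this alkylborane with 5 (Pd(OAc)2/SPhos 3/6 mol%, K3PO4 3 equiv, THF/H2O, 60 °C) comes back to the route at 6.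

**Second: step 1.** Mono-substitution of a symmetrical dihalide can give the 1,3-diester, which is hard to separate from waxy 4. Elimination of 2 can lead to the allyl ester, and the potassium soap dissolves sluggishly in DMF. The fallback forms the ester by acylation instead of carboxylate alkylation. It sets out from 1: Fischer esterification of 1 with 3-bromopropan-1-ol (1.5 equiv, TsOH·H2O 5 mol%, toluene, Dean–Stark reflux) comes back to the route directly at 4. This fallback makes no new compound (F0) and gives only water beside the product.

## Further compounds

F1 | step 2 | allyl docosanoate (prop-2-en-1-yl docosanoate) | CCCCCCCCCCCCCCCCCCCCCC(=O)OCC=C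
F2 | step 2 | 3-(9-borabicyclo[3.3.1]nonan-9-yl)propyl docosanoate | CCCCCCCCCCCCCCCCCCCCCC(=O)OCCCB1C2CCCC1CCC2
F0 | step 1 | none | none
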